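## Retrosynthetic overview

1. Both butyrolactones are cut at the same bond, C(acyl)–CH2. The target comes from a bis(γ-keto ester) by two Felkin–Anh reductions with lactonisation. The bis(γ-keto ester) comes from a core bis(thioester) and two equivalents of an enantiopure β-zincio isobutyrate (a homoenolate). This double Fukuyama coupling joins an acyl carbon to an ester β-carbon, two positions that are both normally electrophilic.
2. The core bis(thioester) comes from a pyrrolo[1,2-a]azepine diester, whose azepane is closed last at N4–C5 by intramolecular reductive amination.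
3. C9 and C10 come from anti conjugate addition of a four-carbon organocopper reagent to a γ-amino (E)-2-ethyl enoate, followed by A(1,3)-controlled protonation.
4. The enoate comes from a trans-5-vinylproline, made from the N-acyliminium ion of Boc-L-pyroglutamate (C3 from the chiral pool, C9a set trans).
5. Ring order: pyrrolidine (bought) → azepane → both lactones together in the last step.

Assumption: locants are those of the pyrrolo[1,2-a]azepine core (C3, N4, C5–C9, C9a), with C10 = CH(Et), C11 and C18 = the two lactone O–CH carbons, C13 and C20 = the two CH(CH3) carbons; the SMILES is read as (3S,9R,9aS,10S,11R,13S,18S,20S).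

## Route

Step 1
Reactants: 1 methyl (2S)-1-(tert-butoxycarbonyl)-5-oxopyrrolidine-2-carboxylate
Product: 3 methyl (2S)-1-(tert-butoxycarbonyl)-5-methoxypyrrolidine-2-carboxylate, via hemiaminal 2 (not isolated)
Conditions: LiBEt3H, THF, −78 °C; aq. NaHCO3 work-up; then MeOH, cat. p-TsOH, rt
Reagents that add atoms: methanol, CO
Why: Partial reduction of the N-acyl lactam carbonyl stops at the hemiaminal at −78 °C while the ester survives, and acid-catalysed N,O-acetal formation gives a storable N-acyliminium precursor; the C2 stereocentre (future C3, S) comes from L-pyroglutamic acid and is not touched.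

Step 2
Reactants: 3 methyl (2S)-1-(tert-butoxycarbonyl)-5-methoxypyrrolidine-2-carboxylate
Product: 4 methyl (2S,5S)-1-(tert-butoxycarbonyl)-5-ethenylpyrrolidine-2-carboxylate
Conditions: CH2=CHMgBr, CuBr·SMe2, BF3·OEt2, Et2O, −78 → −30 °C; aq. NH4Cl work-up
Reagents that add atoms: vinylmagnesium bromide, C=C[Mg]Br
Why: BF3 ionises the N,O-acetal to the N-acyliminium ion, which the Grignard-derived vinylcopper attacks on the face opposite the C2 ester (N-acyliminium alkylation), setting C5 (future C9a, S) trans to the ester.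

Step 3
Reactants: 4 methyl (2S,5S)-1-(tert-butoxycarbonyl)-5-ethenylpyrrolidine-2-carboxylate; 5 ethyl 2-(diethoxyphosphoryl)butanoate
Product: 7 methyl (2S,5S)-1-(tert-butoxycarbonyl)-5-[(1E)-3-ethoxy-2-ethyl-3-oxoprop-1-en-1-yl]pyrrolidine-2-carboxylate, via aldehyde 6 (not isolated)
Conditions: O3, CH2Cl2/MeOH, −78 °C; Me2S; then 5, LiCl, DBU, MeCN, 0 °C → rt
Reagents that add atoms: ozone, [O-][O+]=O (oxygen of 6 only; it is not in 7)
Why: Ozonolysis with reductive work-up gives the α-amino aldehyde, which is olefinated at once under mild Masamune–Roush Horner–Wadsworth–Emmons conditions that do not epimerise it, giving the (E)-enoate with the ester trans to the pyrrolidine; no new stereocentre is formed.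

Step 4
Reactants: 7 methyl (2S,5S)-1-(tert-butoxycarbonyl)-5-[(1E)-3-ethoxy-2-ethyl-3-oxoprop-1-en-1-yl]pyrrolidine-2-carboxylate; 8 2-(3-chloropropyl)-1,3-dioxolane
Product: 11 methyl (2S,5S)-1-(tert-butoxycarbonyl)-5-[(2S,3R)-6-(1,3-dioxolan-2-yl)-1-ethoxy-2-ethyl-1-oxohexan-3-yl]pyrrolidine-2-carboxylate, via Grignard reagent 9 (not isolated), via silyl ketene acetal 10 (not isolated)
Conditions: 8, Mg (I2-activated), THF, 45 °C; then 7, CuBr·SMe2 (10 mol%), Me3SiCl, DMPU, THF, −78 → −40 °C; then AcOH/H2O, 0 °C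
Reagents that add atoms: magnesium, [Mg] (in 9 only); chlorotrimethylsilane, C[Si](C)(C)Cl (Me3Si in 10 only)
Why: In this Me3SiCl-accelerated copper-catalysed conjugate addition the allylic C–H eclipses the alkene (A(1,3) strain against the α-ethyl group) and the nucleophile enters anti to the C–N bond (modified Felkin–Anh), setting C9 (R), and the ketene acetal is then protonated at C10 anti to the larger pyrrolidinyl group with H9 in the enolate plane (A(1,3)-controlled kinetic protonation), setting C10 (S).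

Step 5
Reactants: 11 methyl (2S,5S)-1-(tert-butoxycarbonyl)-5-[(2S,3R)-6-(1,3-dioxolan-2-yl)-1-ethoxy-2-ethyl-1-oxohexan-3-yl]pyrrolidine-2-carboxylate
Product: 13 methyl (3S,9R,9aS)-9-[(2S)-1-ethoxy-1-oxobutan-2-yl]octahydro-1H-pyrrolo[1,2-a]azepine-3-carboxylate, via amino aldehyde 12 (not isolated)
Conditions: TFA/H2O (9:1), CH2Cl2, 0 °C → rt; evaporate; then NaBH(OAc)3, AcOH, ClCH2CH2Cl (0.01 M), rt; aq. NaHCO3 work-up
Reagents that add atoms: water, O (aldehyde oxygen of 12 only)
Why: Aqueous acid removes the Boc group and the dioxolane, the secondary amine (kept protonated so that it does not attack the γ-ester) condenses with the tethered aldehyde to a seven-membered iminium ion that NaBH(OAc)3 reduces (intramolecular reductive amination), closing the azepane without creating or touching a stereocentre.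

Step 6
Reactants: 13 methyl (3S,9R,9aS)-9-[(2S)-1-ethoxy-1-oxobutan-2-yl]octahydro-1H-pyrrolo[1,2-a]azepine-3-carboxylate
Product: 14 S-ethyl (3S,9R,9aS)-9-[(2S)-1-(ethylsulfanyl)-1-oxobutan-2-yl]octahydro-1H-pyrrolo[1,2-a]azepine-3-carbothioate
Conditions: AlMe3 (4 equiv), EtSH (4.4 equiv), CH2Cl2, 0 °C; then 13, rt → 40 °C
Reagents that add atoms: ethanethiol, CCS (two equivalents are taken up, one for each thioester)
Why: Me2AlSEt formed in the flask converts both esters into S-ethyl thioesters (aluminium thiolate transesterification) under non-basic conditions that leave the α-stereocentres C3 and C10 intact.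

Step 7
Reactants: 14 S-ethyl (3S,9R,9aS)-9-[(2S)-1-(ethylsulfanyl)-1-oxobutan-2-yl]octahydro-1H-pyrrolo[1,2-a]azepine-3-carbothioate; 15 methyl (2R)-3-bromo-2-methylpropanoate
Product: 17 methyl (2S)-4-[(3S,9R,9aS)-9-[(3S,6S)-7-methoxy-6-methyl-4,7-dioxoheptan-3-yl]octahydro-1H-pyrrolo[1,2-a]azepin-3-yl]-2-methyl-4-oxobutanoate, via zinc homoenolate 16 (not isolated)
Conditions: 15 (3 equiv), Zn dust, LiCl, THF, 45 °C; then 14, PdCl2(PPh3)2 (10 mol%), THF/toluene, rt; aq. NH4Cl work-up
Reagents that add atoms: zinc, [Zn] (in 16 only); second equivalent of 15 methyl (2R)-3-bromo-2-methylpropanoate, COC(=O)[C@@H](C)CBr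
Why: In this double Fukuyama coupling zerovalent palladium inserts into each acyl–S bond, one equivalent of the β-zincio ester 16 (a homoenolate, the normally electrophilic ester β-carbon used as a nucleophile) transmetalates at each acylpalladium and reductive elimination gives each ketone without over-addition, so C18–C19 and C11–C12 are made in the same operation from two equivalents of 15 and both methyl stereocentres (C20 and C13, S) are carried in unchanged.

Step 8
Reactants: 17 methyl (2S)-4-[(3S,9R,9aS)-9-[(3S,6S)-7-methoxy-6-methyl-4,7-dioxoheptan-3-yl]octahydro-1H-pyrrolo[1,2-a]azepin-3-yl]-2-methyl-4-oxobutanoate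
Product: 19 (3S,5S)-3-methyl-5-[(3S,9R,9aS)-9-[(1S)-1-[(2R,4S)-4-methyl-5-oxooxolan-2-yl]propyl]octahydro-1H-pyrrolo[1,2-a]azepin-3-yl]oxolan-2-one, via bis-hydroxy ester 18 (not isolated)
Conditions: LiBH(s-Bu)3 (2.5 equiv), THF, −78 °C; then AcOH, −78 °C → rt
Reagents that add atoms: none
Why: The bulky hydride reduces both ketones under Felkin–Anh control (anti to the C3–N bond at C18 giving 18S, and anti to ring carbon C9 at C11 giving 11R), and the two γ-oxygens then close onto their methyl esters on warming (lactonisation) to give both butyrolactones with the α-methyl centres untouched.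

## Compound list

1 | methyl (2S)-1-(tert-butoxycarbonyl)-5-oxopyrrolidine-2-carboxylate (Boc-L-pyroglutamic acid methyl ester) | COC(=O)[C@@H]1CCC(=O)N1C(=O)OC(C)(C)C | starting material
2 | methyl (2S)-1-(tert-butoxycarbonyl)-5-hydroxypyrrolidine-2-carboxylate (hemiaminal, both C5 epimers) | COC(=O)[C@@H]1CCC(O)N1C(=O)OC(C)(C)C | intermediate
3 | methyl (2S)-1-(tert-butoxycarbonyl)-5-methoxypyrrolidine-2-carboxylate (both C5 epimers) | COC(=O)[C@@H]1CCC(OC)N1C(=O)OC(C)(C)C | intermediate
4 | methyl (2S,5S)-1-(tert-butoxycarbonyl)-5-ethenylpyrrolidine-2-carboxylate (2,5-trans) | COC(=O)[C@@H]1CC[C@@H](C=C)N1C(=O)OC(C)(C)C | intermediate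
5 | ethyl 2-(diethoxyphosphoryl)butanoate (triethyl 2-phosphonobutyrate) | CCOC(=O)C(CC)P(=O)(OCC)OCC | starting material
6 | methyl (2S,5S)-1-(tert-butoxycarbonyl)-5-formylpyrrolidine-2-carboxylate | COC(=O)[C@@H]1CC[C@@H](C=O)N1C(=O)OC(C)(C)C | intermediate
7 | methyl (2S,5S)-1-(tert-butoxycarbonyl)-5-[(1E)-3-ethoxy-2-ethyl-3-oxoprop-1-en-1-yl]pyrrolidine-2-carboxylate | COC(=O)[C@@H]1CC[C@@H](/C=C(\CC)C(=O)OCC)N1C(=O)OC(C)(C)C | intermediate
8 | 2-(3-chloropropyl)-1,3-dioxolane | ClCCCC1OCCO1 | starting material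
9 | [3-(1,3-dioxolan-2-yl)propyl]magnesium chloride | Cl[Mg]CCCC1OCCO1 | intermediate
10 | methyl (2S,5S)-1-(tert-butoxycarbonyl)-5-[(3R)-6-(1,3-dioxolan-2-yl)-1-ethoxy-2-ethyl-1-(trimethylsilyloxy)hex-1-en-3-yl]pyrrolidine-2-carboxylate (silyl ketene acetal, E/Z mixture) | COC(=O)[C@@H]1CC[C@@H]([C@H](CCCC2OCCO2)C(CC)=C(OCC)O[Si](C)(C)C)N1C(=O)OC(C)(C)C | intermediate
11 | methyl (2S,5S)-1-(tert-butoxycarbonyl)-5-[(2S,3R)-6-(1,3-dioxolan-2-yl)-1-ethoxy-2-ethyl-1-oxohexan-3-yl]pyrrolidine-2-carboxylate | COC(=O)[C@@H]1CC[C@@H]([C@H](CCCC2OCCO2)[C@H](CC)C(=O)OCC)N1C(=O)OC(C)(C)C | intermediate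
12 | methyl (2S,5S)-5-[(2S,3R)-1-ethoxy-2-ethyl-1,7-dioxoheptan-3-yl]pyrrolidine-2-carboxylate (trifluoroacetate salt, in equilibrium with the cyclic iminium ion) | COC(=O)[C@@H]1CC[C@@H]([C@H](CCCC=O)[C@H](CC)C(=O)OCC)N1 | intermediate
13 | methyl (3S,9R,9aS)-9-[(2S)-1-ethoxy-1-oxobutan-2-yl]octahydro-1H-pyrrolo[1,2-a]azepine-3-carboxylate | CC[C@@H]([C@H]1CCCCN2[C@H]1CC[C@H]2C(=O)OC)C(=O)OCC | intermediate
14 | S-ethyl (3S,9R,9aS)-9-[(2S)-1-(ethylsulfanyl)-1-oxobutan-2-yl]octahydro-1H-pyrrolo[1,2-a]azepine-3-carbothioate | CC[C@@H]([C@H]1CCCCN2[C@H]1CC[C@H]2C(=O)SCC)C(=O)SCC | intermediate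
15 | methyl (2R)-3-bromo-2-methylpropanoate | COC(=O)[C@@H](C)CBr | starting material
16 | [(2R)-3-methoxy-2-methyl-3-oxopropyl]zinc bromide | COC(=O)[C@@H](C)C[Zn]Br | intermediate
17 | methyl (2S)-4-[(3S,9R,9aS)-9-[(3S,6S)-7-methoxy-6-methyl-4,7-dioxoheptan-3-yl]octahydro-1H-pyrrolo[1,2-a]azepin-3-yl]-2-methyl-4-oxobutanoate | CC[C@@H]([C@H]1CCCCN2[C@H]1CC[C@H]2C(=O)C[C@H](C)C(=O)OC)C(=O)C[C@H](C)C(=O)OC | intermediate
18 | methyl (2S,4S)-4-hydroxy-4-[(3S,9R,9aS)-9-[(3S,4R,6S)-4-hydroxy-7-methoxy-6-methyl-7-oxoheptan-3-yl]octahydro-1H-pyrrolo[1,2-a]azepin-3-yl]-2-methylbutanoate (formed as its dilithium alkoxide) | CC[C@@H]([C@H]1CCCCN2[C@H]1CC[C@H]2[C@@H](O)C[C@H](C)C(=O)OC)[C@H](O)C[C@H](C)C(=O)OC | intermediate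
19 | (3S,5S)-3-methyl-5-[(3S,9R,9aS)-9-[(1S)-1-[(2R,4S)-4-methyl-5-oxooxolan-2-yl]propyl]octahydro-1H-pyrrolo[1,2-a]azepin-3-yl]oxolan-2-one (CNP0135535.1) | CC[C@@H]([C@H]1CCCCN2[C@H]1CC[C@H]2[C@@H]1C[C@H](C)C(=O)O1)[C@H]1C[C@H](C)C(=O)O1 | target

## Step count and risks

Total step count: 8. Longest linear sequence: 8 (1 → 3 → 4 → 7 → 11 → 13 → 14 → 17 → 19).

The three steps most likely to fail:

**Step 4.** The enoate is trisubstituted and γ-branched, so the conjugate addition may be slow. C10 rests on kinetic protonation, for which I expect only a moderate ratio (epimers separable by chromatography).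

**Step 6.** The C11 ester is α- and β-branched and may resist the aluminium thiolate. The fallback sets out from 13 and comes back at 14. Saponification (LiOH, THF/H2O) gives (3S,9R,9aS)-9-[(1S)-1-carboxypropyl]octahydro-1H-pyrrolo[1,2-a]azepine-3-carboxylic acid F1, which is coupled with ethanethiol by carbodiimide activation (EDC·HCl, cat. DMAP, CH2Cl2/DMF). The tertiary amino acid cannot form an oxazolone, so C3 is safe.

**Step 7.** Two couplings must both work, one at a hindered thioester, in the presence of a free tertiary amine. Keto ester 17 is also epimerisable at C3 and C10 and must be taken into step 8 at once. The fallback sets out from 13 and comes back at 17, replacing the preformed organozinc and palladium by a nickel-catalysed cross-electrophile coupling. The diacid F1 (made as above) is converted with 2,2'-dipyridyl disulfide and PPh3 into S-pyridin-2-yl (3S,9R,9aS)-9-[(2S)-1-oxo-1-(pyridin-2-ylsulfanyl)butan-2-yl]octahydro-1H-pyrrolo[1,2-a]azepine-3-carbothioate F2. This is coupled reductively (NiCl2(dme), 4,4'-di-tert-butyl-2,2'-bipyridine, Zn, DMA, rt) with two equivalents of methyl (2R)-3-iodo-2-methylpropanoate F3, obtained from 15 with NaI in acetone. The alkylnickel species plays the homoenolate role and the product is 17.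

Further compounds
F1 | step 6 | (3S,9R,9aS)-9-[(1S)-1-carboxypropyl]octahydro-1H-pyrrolo[1,2-a]azepine-3-carboxylic acid | CC[C@@H]([C@H]1CCCCN2[C@H]1CC[C@H]2C(=O)O)C(=O)O
F2 | step 7 | S-pyridin-2-yl (3S,9R,9aS)-9-[(2S)-1-oxo-1-(pyridin-2-ylsulfanyl)butan-2-yl]octahydro-1H-pyrrolo[1,2-a]azepine-3-carbothioate | CC[C@@H]([C@H]1CCCCN2[C@H]1CC[C@H]2C(=O)Sc1ccccn1)C(=O)Sc1ccccn1
F3 | step 7 | methyl (2R)-3-iodo-2-methylpropanoate | COC(=O)[C@@H](C)CI
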